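The runs are calculated from invented constants, and the scatter is random.

**The load.** Divide the substrate charged by the catalyst charged before anything else. Delta carries 417 turnovers per catalyst; I call this the load, the turnovers each catalyst must make to empty a flask.

| setting | east | south-east | south-west | eta | epsilon | delta | beta |
|---|---|---|---|---|---|---|---|
| substrate | 12 mM | 12 mM | 9.8 mM | 12 mM | 4.0 mM | 25 mM | 12 mM |
| free catalyst | 0.043 mM | 0.10 mM | 0.12 mM | 0.12 mM | 0.060 mM | 0.060 mM | 0.060 mM |
| temperature | −10 °C | 10 °C | −10 °C | 25 °C | 25 °C | −5 °C | 25 °C |
| remark | run made earlier | run made earlier | run made earlier |  |  |  |  |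
| time |  |  |  | 20 h | 20 h | 20 h | 20 h |

- east (time / h: product / %): 15.0: 0.5; 50.0: 1.9; 72.0: 3.1; 120: 4.8
- south-east (time / h: product / %): 10.0: 15.0; 20.0: 28.4; 30.0: 40.3; 40.0: 51.5
- south-west (time / h: product / %): 15.0: 2.7; 50.0: 6.7; 72.0: 8.7; 120: 14.8

(each reading ± 0.3 percentage points)

- a reading or a percentage of product counts all its forms, free or not

- the flasks by amount of product, in percent of the substrate charged, highest first, at 20 h (eta / epsilon / delta / beta)
- the amount of product, in percent of the substrate charged of the flask you put first, at 20 h
- the amount of product, in percent of the substrate charged of the flask you put last, at 20 h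

**First instants.** I suppose that in delta free catalyst quickly binds substrate as catalyst intermediate, and that a second step, there the rate-limiting step, releases product. Binding the whole catalyst charge of delta takes hardly any of the substrate, so c(substrate) starts at its charge.

**The middle.** The south-west run, late readings, gives 0.0945 /h per catalyst. The first south-east reading gives 1.80 /h. Taking the logarithm of speed as straight in temperature, −5 °C lies one step of four up from −10 °C to 10 °C, which gives 0.197 /h. This may run low, since delta holds more substrate than those runs.

**The end.** In 20 h I expect 3.95 turnovers in delta, far below its load, so product is their ratio, 0.948%. At 25 °C the same line gives 16.4 /h, or 328 turnovers, above beta's load of 200, the highest of the three. So I put delta last and leave the other three unranked.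

**The forecast.** It says eta > epsilon > beta > delta, with 98.7% first and 1.5% last, the latter above my figure. Its ground for the catalyst is “Steady rates scale with catalyst.”

**The flask.** It gives eta > epsilon > beta > delta, with 95.9% and 1.56%, crystals counted.

    substrate + free catalyst ⇌ catalyst intermediate (K = 180 /M, k = 4200 /M/h, Ea = 37.0 kJ/mol, ΔH = 13.0 kJ/mol)
    catalyst intermediate → free catalyst + product (k = 18.0 /h, Ea = 81.0 kJ/mol)
    crystals ⇌ product, rate k3*(cs3 - [product]) while solid is left; crystals form when [product] > cs3 (solubility = 0.210 mM, k = 3.20 /h)
    (constants at 25 °C)

**What ran.** In delta, catalyst intermediate holds 70.1% of the catalyst at 10.0 h and 69.9% at 20.0 h, while substrate stands at 98.3%. At 8.93 h the intermediate falls back 17 times faster than it goes on. Against the load, 1.56% is 6.51 turnovers, above my 3.95. A repeat of delta at 10 °C gives 11.1%, above the forecast's low of 1.5%. A flask like delta with 0.024 mM of free catalyst has load 1042, and its 0.626% is 6.52 turnovers.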